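The numbers in the tables were generated by integration on assumed constants, and the scatter is random.

The target tells little after the early minutes of these runs. In oak it reads 37% at 5.00 min and 35% at 12.0 min, while the isomer of the product climbs from 16% to 44%, so the isomer is the reading to watch.

in all of them: starting material 10 mM; free catalyst 0.20 mM
- oak: second substrate 14 mM; partner 15 mM; run made earlier
- cedar: second substrate 22 mM; partner 15 mM; run made earlier
- flask: second substrate 10.0 mM; partner 15.0 mM; time 10 min

- oak (time / min: target / %, isomer of the product / %): 2.50: 28, 3; 5.00: 37, 16; 8.00: 36, 34; 10.0: 35, 39; 12.0: 35, 44
- cedar (time / min: target / %, isomer of the product / %): 1.00: 12, 2; 3.00: 28, 7; 6.00: 36, 16; 8.00: 35, 23; 12.0: 34, 39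

(standard deviation of a reading: 1.5 percentage points)

- why nothing more happens at 10 min, or that something still does (forward and back rates have come level / all of the starting material has reacted / it is still moving / the partner has run out first / no working catalyst is left)
- target at 10 min, in percent of the starting material charged
- isomer of the product at 10 min, in percent of the starting material charged

- reactions considered so far: partner + catalyst intermediate B -> free catalyst + second product; second substrate + free catalyst <-> catalyst intermediate B; partner + catalyst intermediate A -> free catalyst + target; starting material + free catalyst <-> catalyst intermediate A; target + free catalyst <-> isomer of the product + free catalyst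
- the reaction counts as stopped when no species that holds the starting material changes by six tenths of a point or more over the second half of the time

Oak and cedar differ in second substrate, and I read their tables row against row. Cedar at 6.00 min gives 36% target and 16% isomer, oak at 5.00 min gives 37% and 16%. Cedar at 12.0 min gives 34% and 39%, oak at 10.0 min gives 35% and 39%. Both pairs show the same stretch of the time axis, s = 1.20.

I read this as competitive inhibition: second substrate, at charge c, holds catalyst as catalyst intermediate B with strength b, so I let the clock of a run go as one over (one plus b c), leaving catalyst intermediate A out of this balance as a simplification. With that clock steady, the isomer rate integrates in closed form to a reading that depends on time divided by (one plus b c). The stretch, a reading with the scatter of its rows, gives b = 38.5 L mol⁻¹.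

The clock factor f, oak's (one plus b c) over the flask's, is 1.11. So the flask at 10 min should read like oak at 11.1 min. Between oak's last two rows that means target 35% and isomer 41.8%. Oak's isomer still gains 5 percentage points across those rows, so I expect it still moving.

The forecast says it is still moving, target 33% (29% to 37%) and isomer 47% (41% to 53%), holding that “Second substrate therefore ties up free catalyst”. We part on the isomer, 47% against my 41.8%.

The flask gives: it is still moving, target 36.1%, isomer 42.0%.

    partner + catalyst intermediate B → free catalyst + second product (k = 22.0 L mol⁻¹ s⁻¹)
    second substrate + free catalyst ⇌ catalyst intermediate B (K = 57.0 L mol⁻¹, k = 18.0 L mol⁻¹ s⁻¹)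
    partner + catalyst intermediate A → free catalyst + target (k = 30.0 L mol⁻¹ s⁻¹)
    starting material + free catalyst ⇌ catalyst intermediate A (K = 230 L mol⁻¹, k = 41.0 L mol⁻¹ s⁻¹)
    target + free catalyst ⇌ isomer of the product + free catalyst, rate k5*[free catalyst]*[target] forward; the back reaction follows from the equilibrium constant (K = 2.20, k = 27.0 L mol⁻¹ s⁻¹)

In the flask, half of the turnover up to 10 min of the step from starting material + free catalyst to catalyst intermediate A is done by 2.81 min, and at 5.00 min target stands at 37.3%. From there target reads 36.1% at 10 min while isomer climbs from 19.5% to 42.0%, with the backward turnover of the step from target to isomer 29% of the forward one. The same charge read at 6.0 min maps by f to oak at 6.67 min, where oak's rows give isomer 26.0%, and that neighbour flask holds 24.7%.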